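**Retrosynthetic overview**

- The target is ring D (an acylated 4,4-dimethylcyclohexane-1,3,5-trione enol) fused through dihydropyran ring C to a hydroazulene (cyclopentane ring A, cycloheptane ring B).
- Rings A and B are unravelled to the eleven-membered ring of humulene: an 8,9-epoxide, installed by catalyst-controlled epoxidation (source of absolute configuration), triggers transannular cation–olefin cyclization with ring contraction.
- Ring C comes from a three-component Knoevenagel/hetero-Diels–Alder union of isobutyrylfilicinic acid, formaldehyde and α-humulene.
- Ring D comes from a one-flask [4+2] Claisen/Dieckmann annulation of the methyl isobutyrate enolate with diketene. It forms the bond from the quaternary gem-dimethyl carbon to the ring ketone carbon and the bond from the CH2-bearing ring carbon to the enol-ether carbon. The enabling feature is that in ring D the non-enolisable gem-dimethyl carbon lies between two oxygenated carbons and the three ring oxygens alternate (1,3,5), so ring D is one dimethylketene unit joined to one diketene unit; the quaternary carbon keeps its ester electrophilic and blocks aromatisation.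
- Order of ring formation: D, then C, then A and B together.

Key step: step 1

Remark on the chemistry: terpene atoms are named by humulene numbering (C1H=C2(CH3)–C3H2–C4H=C5H–C6(CH3)2–C7H2–C8H=C9(CH3)–C10H2–C11H2), which is kept through all later steps; ring-D enols are drawn in one tautomeric form.

**Step 1**
Reactants: 1 methyl isobutyrate; 2 diketene (4-methylideneoxetan-2-one)
Product: 5 filicinic acid (3,5-dihydroxy-4,4-dimethylcyclohexa-2,5-dien-1-one), via lithium ester enolate 3 (not isolated), via dilithium dienolate 4 (not isolated)
Conditions: LiN(i-Pr)2 (1.05 equiv), THF, −78 °C; 2 (1.0 equiv), −78 °C; LiN(i-Pr)2 (1.2 equiv), −78 to 0 °C; aq. HCl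
Reagents that add atoms: none
Why: Enolate 3 should attack the strained lactone carbonyl of 2 at carbon (Claisen-type C-acetoacetylation), which joins the fully substituted gem-dimethyl carbon to the future ring ketone carbon; the second portion of base converts the resulting β-diketonate into dienolate 4, whose terminal carbanion closes onto the methyl ester (Dieckmann condensation) and so joins the future CH2-bearing ring carbon to the future enol-ether carbon with loss of methoxide. The closest known reaction types are the C-acylation of ester enolates by acid chlorides and by diketene, and the acylation of 1,3-diketone dianions at their terminal carbon by esters. Ring D closes in a 6-exo-trig mode (carbanion onto ester carbonyl). No stereocenter is formed. The step needs C- instead of O-acylation and ring closure through the terminal instead of the central carbon; the quaternary α-carbon secures this, because the ester next to it cannot enolise and stays electrophilic, while the dianion reacts at its more basic terminal carbon. The trione is withdrawn from all equilibria as its stabilised enolate, and any O-cyclised enol lactone would be reopened by the methoxide set free.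

**Step 2**
Reactants: 5 filicinic acid; 6 isobutyric acid
Product: 8 isobutyrylfilicinic acid (3,5-dihydroxy-6,6-dimethyl-2-(2-methylpropanoyl)cyclohexa-2,4-dien-1-one), via enol ester 7 (not isolated)
Conditions: DCC (1.1 equiv), DMAP (1.2 equiv), CH2Cl2–DMF, 0 °C to rt
Reagents that add atoms: none
Why: The carbodiimide-activated acid should O-acylate an enol oxygen of 5 to give 7, and DMAP then relays the acyl group from oxygen to the ring carbon (O-to-C acyl migration known for cyclic 1,3-diones), the hydrogen-bonded 2-acyl trione being the thermodynamic sink; the two ring CH positions of 5 are equivalent by symmetry, and one equivalent of acid limits double acylation.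

**Step 3**
Reactants: 8 isobutyrylfilicinic acid; 9 formaldehyde (as paraformaldehyde); 10 α-humulene
Product: 12 (±)-tricyclic hetero-Diels–Alder adduct (rings C/D trans-fused to the eleven-membered 4E,8E-diene ring; (1S,2R) enantiomer drawn), via methylene triketone 11 (not isolated)
Conditions: 9 (2 equiv), 10 (3 equiv), NaOAc (0.2 equiv), AcOH (0.2 equiv), 1,4-dioxane, 80 °C
Reagents that add atoms: none
Why: Knoevenagel condensation at the free ring CH of 8 should give the electron-poor heterodiene 11, which undergoes an inverse-electron-demand hetero-Diels–Alder reaction (domino Knoevenagel/hetero-Diels–Alder, known for cyclic 1,3-diones and acylphloroglucinols with terpene alkenes) with the strained trisubstituted C1=C2 bond of 10; the carbonyl next to the gem-dimethyl carbon acts as the hetero atom because the other flanking oxygen is held as the enol hydrogen-bonded to the acyl group, CH2 bonds to the less substituted C1 and oxygen to C2, and suprafacial addition to the E alkene sets C1–H trans to C2–CH3 in racemic form.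

**Step 4**
Reactants: 12 (±)-tricyclic adduct
Product: 13 (1S,2R,8R,9R)-8,9-epoxide of 12
Conditions: 1,2:4,5-di-O-isopropylidene-β-D-erythro-2,3-hexodiulo-2,6-pyranose (D-fructose-derived Shi ketone, C12H18O6, 0.3 equiv), KHSO5 (0.7 equiv, as 2KHSO5·KHSO4·K2SO4), K2CO3, Bu4NHSO4 (cat.), MeCN/CH2(OMe)2–aq. Na2B4O7 buffer (pH 10.5), −10 °C, stopped near half conversion
Reagents that add atoms: potassium peroxymonosulfate (KHSO5), [K+].[O-]S(=O)(=O)OO
Why: The chiral dioxirane (Shi epoxidation) delivers oxygen to E-trisubstituted alkenes in the (R,R) sense and is used here as a catalyst-controlled kinetic resolution of racemic 12: in the (1S,2R) enantiomer the catalyst-preferred face of C8=C9 should coincide with the exposed outer face of the eleven-membered ring and give 13, whereas the antipode is mismatched and is left behind or gives a separable diastereomer; the disubstituted C4=C5 bond beside the quaternary carbon and the conjugated enol ether of ring D are less nucleophilic.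

**Step 5**
Reactants: 13 (1S,2R,8R,9R)-epoxide
Product: 14 target compound CNP0510355.1
Conditions: p-TsOH·H2O (0.2 equiv), CH2Cl2, 0 °C to rt
Reagents that add atoms: none
Why: Acid should open the epoxide at tertiary C9 while C4 of the C4=C5 bond attacks from the rear (inversion at C9, ring B and a six-membered ring formed; the C8–O bond is untouched and becomes the secondary alcohol), the secondary cation at C5 is quenched by a 1,2-shift of C7 from C6 to C5 on the same face (Wagner–Meerwein ring contraction to ring A, which turns the E geometry into the trans relationship of C4–H and C5–H), and the resulting 2-propyl cation loses a methyl proton to give the isopropenyl group; this is an epoxide-initiated transannular cation–olefin cyclization of the kind known for humulene epoxides.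

**Compound list**

1 | methyl isobutyrate (methyl 2-methylpropanoate) | COC(=O)C(C)C | starting material
2 | diketene (4-methylideneoxetan-2-one) | C=C1CC(=O)O1 | starting material
3 | lithium 1-methoxy-2-methylprop-1-en-1-olate (enolate of 1) | [Li+].COC([O-])=C(C)C | intermediate
4 | dilithium dienolate of methyl 2,2-dimethyl-3,5-dioxohexanoate | [Li+].[Li+].COC(=O)C(C)(C)C([O-])=CC([O-])=C | intermediate
5 | filicinic acid (3,5-dihydroxy-4,4-dimethylcyclohexa-2,5-dien-1-one) | CC1(C)C(O)=CC(=O)C=C1O | intermediate
6 | isobutyric acid (2-methylpropanoic acid) | CC(C)C(=O)O | starting material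
7 | 5-hydroxy-6,6-dimethyl-3-oxocyclohexa-1,4-dien-1-yl 2-methylpropanoate (enol ester of 5) | CC(C)C(=O)OC1=CC(=O)C=C(O)C1(C)C | intermediate
8 | isobutyrylfilicinic acid (3,5-dihydroxy-6,6-dimethyl-2-(2-methylpropanoyl)cyclohexa-2,4-dien-1-one) | CC(C)C(=O)C1=C(O)C=C(O)C(C)(C)C1=O | intermediate
9 | formaldehyde (used as paraformaldehyde) | C=O | starting material
10 | α-humulene ((1E,4E,8E)-2,6,6,9-tetramethylcycloundeca-1,4,8-triene) | C1/C(C)=C/CC(C)(C)/C=C/C/C(C)=C/C1 | starting material
11 | 5-hydroxy-2,2-dimethyl-6-methylidene-4-(2-methylpropanoyl)cyclohex-4-ene-1,3-dione (methylene triketone, o-quinone methide type) | C=C1C(=O)C(C)(C)C(=O)C(C(=O)C(C)C)=C1O | intermediate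
12 | (±)-adduct: ring D (enol, isobutyryl, gem-dimethyl, ketone) fused through dihydropyran ring C to the eleven-membered ring with 4E and 8E double bonds, C1–H trans to C2–CH3; racemate, the (1S,2R) enantiomer that is carried on is drawn | C1/C(C)=C/CC(C)(C)/C=C/C[C@@]2(C)OC3=C(C[C@@H]2C1)C(O)=C(C(=O)C(C)C)C(=O)C3(C)C | intermediate
13 | (1S,2R,8R,9R)-8,9-epoxide of 12 (trans-epoxide, 4E alkene retained) | C1[C@@]2(C)O[C@@H]2CC(C)(C)/C=C/C[C@@]3(C)OC4=C(C[C@@H]3C1)C(O)=C(C(=O)C(C)C)C(=O)C4(C)C | intermediate
14 | CNP0510355.1: ring A cyclopentane (isopropenyl at C5, secondary OH at C8, angular CH3 at C9), ring B cycloheptane, ring C dihydropyran, ring D acylated dienone; (1S,2R,4S,5R,8R,9R) in humulene numbering | C=C(C)[C@@H]1C[C@@H](O)[C@]2(C)CC[C@H]3CC4=C(O[C@]3(C)C[C@@H]12)C(C)(C)C(=O)C(C(=O)C(C)C)=C4O | target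

**Step count and risks**

Total step count: 5. Longest linear sequence: 5 steps (from methyl isobutyrate and diketene).

Steps most likely to fail:

1. Step 4. The resolution may be inefficient (poor discrimination between the two enantiomers of 12), and the basic oxidising medium may attack the acidic ring-D triketone as its enolate. Fallback: setting out from 12, substrate-controlled epoxidation with m-CPBA/NaHCO3 in CH2Cl2 at 0 °C (peripheral attack on the outer face of C8=C9) gives the racemic epoxide, that is 13 together with the mirror-image epoxide F1. The conditions of step 5 then give 14 together with the mirror-image product F2. The enantiomers are separated by preparative HPLC on a chiral stationary phase (cellulose tris(3,5-dimethylphenylcarbamate)), and the route is rejoined at 14.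

2. Step 5. The cation may partition into competing methyl or hydride shifts instead of the ring contraction, or lose its final proton toward the ring to give the isopropylidene isomer. Fallback: setting out from 13, the cyclization is run in aqueous H2SO4/acetone so that the terminal tertiary cation is captured by water as the 2-hydroxypropan-2-yl diol F3. The tertiary hydroxyl is then dehydrated selectively with Ph2S[OC(CF3)2Ph]2 (Martin sulfurane), which leaves the secondary ring-A hydroxyl alone, and the route is rejoined at 14.

3. Step 1. Diketene may oligomerise or be deprotonated by the enolate instead of being C-acylated, and proton transfer may outrun the ring closure. Fallback: setting out from 1, the lithium enolate is acylated with acetyl chloride to give methyl 2,2-dimethyl-3-oxobutanoate F4. Its ketone enolate (LiN(SiMe3)2, 2.2 equiv, THF, −78 °C) is acylated with N-methoxy-N-methylacetamide to give methyl 2,2-dimethyl-3,5-dioxohexanoate F5. The isolated diketo ester is cyclised through its dianion (LiN(i-Pr)2, 2.2 equiv, THF, −78 to 0 °C; aq. HCl), and the route is rejoined at 5.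

**Further compounds**

F1 | step 4 | mirror image of epoxide 13, (1R,2S,8S,9S) | C1[C@]2(C)O[C@H]2CC(C)(C)/C=C/C[C@]3(C)OC4=C(C[C@H]3C1)C(O)=C(C(=O)C(C)C)C(=O)C4(C)C
F2 | step 4 | mirror image of target 14 | C=C(C)[C@H]1C[C@H](O)[C@@]2(C)CC[C@@H]3CC4=C(O[C@@]3(C)C[C@H]12)C(C)(C)C(=O)C(C(=O)C(C)C)=C4O
F3 | step 5 | 2-hydroxypropan-2-yl diol (hydrate of 14 at the isopropenyl group) | CC(C)(O)[C@@H]1C[C@@H](O)[C@]2(C)CC[C@H]3CC4=C(O[C@]3(C)C[C@@H]12)C(C)(C)C(=O)C(C(=O)C(C)C)=C4O
F4 | step 1 | methyl 2,2-dimethyl-3-oxobutanoate | COC(=O)C(C)(C)C(C)=O
F5 | step 1 | methyl 2,2-dimethyl-3,5-dioxohexanoate | COC(=O)C(C)(C)C(=O)CC(C)=O
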